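**Retrosynthetic overview**

1. The target is (3R)-8-hydroxy-3-(11-hydroxyundecyl)-6-methoxy-3,4-dihydro-1H-isochromen-1-one (side chain numbered C1′ on C3 to C11′ bearing OH); the last step frees the C8 phenol of the 6,8-dimethoxy lactone 10 by chelation-controlled demethylation.
2. Key disconnection C4′–C5′: a nickel hydride reductive hydroalkylation joins the terminal olefin of lactone 7 (C3′=C4′) with unprotected 7-iodoheptan-1-ol 9; neither carbon is a preformed organometallic, and the silane hydride turns C4′ into the nucleophilic partner only inside the catalytic cycle.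
3. Enabling feature: the C3 substituent of the isochromanone (benzo-fused δ-lactone) ring is an unbranched run of ten methylenes (C1′–C10′) with no heteroatom or stereocentre before the C11′ hydroxyl, so C4′ can be the CH2 end of a monosubstituted olefin two methylenes away from the C3–O stereocentre and C5′ a primary iodide.
4. Rings: the benzene ring is bought with both oxygens in place; the lactone is the only ring formed (step 3, acyl transfer), after amide-directed ortho-metalation and opening of (R)-1,2-epoxy-5-hexene has made the C4–C4a bond and delivered C3 with its configuration.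

Key step: step 5

Remark on the chemistry: C3 is (R) (O > C4 > C1′ > H); (R)-1,2-epoxy-5-hexene is taken as a commercial building block, and the primary hydroxyl of the C7 partner is assumed to pass the nickel step unprotected, any silyl ether formed from the alkoxysilane being cleaved in the acidic work-up.

**Route**

Step 1
Reactants: 1 2,4-dimethoxybenzoyl chloride
Product: 2 N,N-diethyl-2,4-dimethoxybenzamide
Conditions: Et2NH (1.2 equiv), 2 M aq. NaOH, CH2Cl2, 0 °C to rt
Reagents that add atoms: diethylamine, CCNCC
Why: Schotten–Baumann acylation of a secondary amine by an aroyl chloride installs the tertiary amide that serves as ortho-directing group and as the latent lactone carbonyl.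

Step 2
Reactants: 2 N,N-diethyl-2,4-dimethoxybenzamide; 3 (2R)-2-(but-3-en-1-yl)oxirane [(R)-1,2-epoxy-5-hexene]
Product: 6 N,N-diethyl-2-[(2R)-2-hydroxyhex-5-en-1-yl]-4,6-dimethoxybenzamide, via aryllithium 4 (not isolated), via arylmagnesium bromide 5 (not isolated)
Conditions: s-BuLi (1.1 equiv), TMEDA, THF, −78 °C; MgBr2·OEt2 (1.1 equiv), −78 to −30 °C; CuI (10 mol%), 3, −30 to 0 °C; H2O
Reagents that add atoms: none
Why: Directed ortho-metalation puts lithium on C6, the only position ortho to the diethylamide; after Li-to-Mg transmetalation the copper-catalysed Grignard opening of the terminal epoxide proceeds by SN2 attack at its unsubstituted CH2, so the C–O stereocentre of 3 is not touched and becomes C3 with (R) configuration.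

Step 3
Reactants: 6 N,N-diethyl-2-[(2R)-2-hydroxyhex-5-en-1-yl]-4,6-dimethoxybenzamide
Product: 7 (3R)-3-(but-3-en-1-yl)-6,8-dimethoxy-3,4-dihydro-1H-isochromen-1-one
Conditions: TsOH·H2O (0.2 equiv), PhMe, reflux, slow N2 sweep
Reagents that add atoms: none
Why: Acid-catalysed intramolecular acyl transfer (lactonisation) of the secondary hydroxyl onto the twisted, di-ortho-substituted tertiary amide closes the six-membered lactone with loss of volatile diethylamine; the C3–O bond is not broken, so the configuration is retained, and the unactivated terminal olefin should survive a catalytic sulfonic acid in toluene.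

Step 4
Reactants: 8 7-bromoheptan-1-ol
Product: 9 7-iodoheptan-1-ol
Conditions: NaI (1.5 equiv), acetone, reflux
Reagents that add atoms: sodium iodide, [Na+].[I-]
Why: Finkelstein halide exchange (SN2), driven by precipitation of sodium bromide from acetone, gives the primary iodide needed for easy halogen abstraction by nickel.

Step 5
Reactants: 7 (3R)-3-(but-3-en-1-yl)-6,8-dimethoxy-3,4-dihydro-1H-isochromen-1-one; 9 7-iodoheptan-1-ol
Product: 10 (3R)-3-(11-hydroxyundecyl)-6,8-dimethoxy-3,4-dihydro-1H-isochromen-1-one
Conditions: NiBr2·diglyme (10 mol%), dtbbpy (12 mol%), (EtO)2MeSiH (2.5 equiv), Na2CO3 (2 equiv), 9 (1.5 equiv), DMA, 25 °C; 1 M HCl wash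
Reagents that add atoms: none
Why: Nickel hydride reductive hydroalkylation (anti-Markovnikov olefin hydrocarbonation): a bipyridine-ligated Ni–H, formed from the nickel(II) salt, the silane and carbonate, inserts the monosubstituted C3′=C4′ olefin of 7 with nickel on the terminal carbon C4′, the primary iodide 9 is activated by single-electron halogen abstraction to the 7-hydroxyheptyl radical, which is captured at nickel, and C(sp3)–C(sp3) reductive elimination forms the C4′–C5′ bond. The closest known reaction type is the nickel-catalysed, silane-mediated coupling of unactivated α-olefins with primary alkyl iodides, which gives linear products and leaves esters, aryl ethers and hydroxyl groups alone. No ring is closed and no stereocentre is formed; the C3 stereocentre lies two methylenes from the olefin and takes no part, and a bipyridine ligand without 6,6′-substituents is chosen so that the alkylnickel is captured before nickel can chain-walk toward C3. The step needs linear regioselectivity and cross- over homo-coupling: the first is secured by the unhindered terminal olefin, which has no aryl group or heteroatom next to it to stabilise a branched alkylnickel, the second by the mechanism, since only the olefin can give the alkylnickel and only the iodide the radical. The iodide is used in excess to cover its hydrodeiodination, and the dilute acid wash removes any silyl ether formed at the free hydroxyl.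

Step 6
Reactants: 10 (3R)-3-(11-hydroxyundecyl)-6,8-dimethoxy-3,4-dihydro-1H-isochromen-1-one
Product: 11 (3R)-8-hydroxy-3-(11-hydroxyundecyl)-6-methoxy-3,4-dihydro-1H-isochromen-1-one
Conditions: BCl3 (3 equiv, 1 M in CH2Cl2), CH2Cl2, −78 to 0 °C; H2O
Reagents that add atoms: none
Why: Chelation-controlled Lewis acid cleavage of an aryl methyl ether: boron trichloride bridges the lactone carbonyl oxygen and the peri C8 methoxy oxygen in a six-membered chelate, so chloride attacks only that methyl group, while the non-chelated C6 methyl ether, the lactone and the stereocentre are left alone and the B–O bonds at both hydroxyls hydrolyse on work-up.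

**Compound list**

1 | 2,4-dimethoxybenzoyl chloride | COc1ccc(C(=O)Cl)c(OC)c1 | starting material
2 | N,N-diethyl-2,4-dimethoxybenzamide | CCN(CC)C(=O)c1ccc(OC)cc1OC | intermediate
3 | (2R)-2-(but-3-en-1-yl)oxirane [(R)-1,2-epoxy-5-hexene] | C=CCC[C@@H]1CO1 | starting material
4 | N,N-diethyl-2-lithio-4,6-dimethoxybenzamide (aryllithium) | [Li]c1cc(OC)cc(OC)c1C(=O)N(CC)CC | intermediate (not isolated)
5 | [2-(diethylcarbamoyl)-3,5-dimethoxyphenyl]magnesium bromide | Br[Mg]c1cc(OC)cc(OC)c1C(=O)N(CC)CC | intermediate (not isolated)
6 | N,N-diethyl-2-[(2R)-2-hydroxyhex-5-en-1-yl]-4,6-dimethoxybenzamide | C=CCC[C@@H](O)Cc1cc(OC)cc(OC)c1C(=O)N(CC)CC | intermediate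
7 | (3R)-3-(but-3-en-1-yl)-6,8-dimethoxy-3,4-dihydro-1H-isochromen-1-one | COc1cc(OC)c2c(c1)C[C@@H](CCC=C)OC2=O | intermediate
8 | 7-bromoheptan-1-ol | OCCCCCCCBr | starting material
9 | 7-iodoheptan-1-ol | OCCCCCCCI | intermediate
10 | (3R)-3-(11-hydroxyundecyl)-6,8-dimethoxy-3,4-dihydro-1H-isochromen-1-one | COc1cc(OC)c2c(c1)C[C@@H](CCCCCCCCCCCO)OC2=O | intermediate
11 | (3R)-8-hydroxy-3-(11-hydroxyundecyl)-6-methoxy-3,4-dihydro-1H-isochromen-1-one | COc1cc(O)c2c(c1)C[C@@H](CCCCCCCCCCCO)OC2=O | target

**Step count**

Total steps: 6. Longest linear sequence: 5 (steps 1, 2, 3, 5, 6); step 4 prepares the second fragment.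

**Steps most likely to fail, with fallbacks**

Step 5 (nickel hydride hydroalkylation). What may go wrong: isomerisation of the terminal olefin by reversible Ni–H insertion followed by branched coupling, and reduction of the iodide to the alkane faster than cross-coupling. The fallback sets out from 7 and 8 and comes back at 10. The olefin of 7 is hydroborated with 9-BBN (THF, 0 °C to rt), which places boron on C4′ and should give (3R)-3-[4-(9-borabicyclo[3.3.1]nonan-9-yl)butyl]-6,8-dimethoxy-3,4-dihydro-1H-isochromen-1-one F1. This is used in solution in a B-alkyl Suzuki–Miyaura alkyl–alkyl coupling with 7-bromoheptan-1-ol 8 [Pd(OAc)2, PCy3, K3PO4·H2O, THF, rt]. The same C4′–C5′ bond is then formed from a stoichiometric organoborane under palladium catalysis, and the product should be 10.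

Step 2 (ortho-metalation and epoxide opening). What may go wrong: metalation between the two methoxy groups competing with the amide-directed metalation at C6, and opening of the epoxide by bromide from the magnesium salt competing with aryl transfer. The fallback sets out from 3 and comes back at 7. 1-Bromo-3,5-dimethoxybenzene F2 is converted with magnesium (THF) into (3,5-dimethoxyphenyl)magnesium bromide F3, which opens 3 under CuI catalysis to (2R)-1-(3,5-dimethoxyphenyl)hex-5-en-2-ol F4. Electrophilic bromination (NBS, MeCN, 0 °C) ortho to the side chain and para to a methoxy group should give (2R)-1-(2-bromo-3,5-dimethoxyphenyl)hex-5-en-2-ol F5. Palladium-catalysed carbonylative lactonisation [Pd(OAc)2, dppf, CO, K2CO3, PhMe, 100 °C] then closes the lactone to 7. No directing group is needed on this path, and the lactone carbonyl comes from carbon monoxide.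

Step 3 (lactonisation). What may go wrong: acid-promoted addition of the C3 hydroxyl across the terminal olefin, or stalling of the acyl transfer as the liberated amine neutralises the catalyst. The fallback sets out from 6 and comes back at 10, and changes the order of events. Compound 6 is first coupled with 9 under the conditions of step 5 to N,N-diethyl-2-[(2R)-2,13-dihydroxytridecyl]-4,6-dimethoxybenzamide F6, in which no olefin is left. F6 is then lactonised under forcing acid (TsOH·H2O 1.5 equiv, PhMe, reflux) to 10; the six-membered lactone at the secondary hydroxyl is favoured over any reaction of the remote primary hydroxyl.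

**Further compounds**

F1 | step 5 | (3R)-3-[4-(9-borabicyclo[3.3.1]nonan-9-yl)butyl]-6,8-dimethoxy-3,4-dihydro-1H-isochromen-1-one | COc1cc(OC)c2c(c1)C[C@@H](CCCCB3C4CCCC3CCC4)OC2=O
F2 | step 2 | 1-bromo-3,5-dimethoxybenzene | COc1cc(Br)cc(OC)c1
F3 | step 2 | (3,5-dimethoxyphenyl)magnesium bromide | COc1cc([Mg]Br)cc(OC)c1
F4 | step 2 | (2R)-1-(3,5-dimethoxyphenyl)hex-5-en-2-ol | C=CCC[C@@H](O)Cc1cc(OC)cc(OC)c1
F5 | step 2 | (2R)-1-(2-bromo-3,5-dimethoxyphenyl)hex-5-en-2-ol | C=CCC[C@@H](O)Cc1cc(OC)cc(OC)c1Br
F6 | step 3 | N,N-diethyl-2-[(2R)-2,13-dihydroxytridecyl]-4,6-dimethoxybenzamide | OCCCCCCCCCCC[C@@H](O)Cc1cc(OC)cc(OC)c1C(=O)N(CC)CC
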